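**Plan**

1. The target is an achiral chain of six oxygenated benzene rings (A–F in SMILES order) joined by five diaryl ether bonds. All hydroxyls are carried as methyl ethers except the two on ring C.
2. After the O-alkyl bonds, the retrosynthesis cuts ring C itself at C1–C2, C4–C5 and C5–C6. Ring C has oxygens at C1, C3, C4 and C5, hydrogens at C2 and C6, and C1/C4 are the ethers to rings B and D; an aryl ethynyl ether (C1, C6) and a 4-aryloxy-3-ethoxycyclobutenone (C2–C5) deliver exactly this pattern.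
3. The cyclobutenone is cut to a DEF aryloxyketene and ethoxyacetylene, the ynol ether to the AB phenol and trichloroethylene. The A–O–B, E–O–F and D–O–E bonds are cut last (SNAr or copper coupling onto a halobenzaldehyde, then Baeyer–Villiger oxidation of the aldehyde to the next phenol).
4. Forward: rings A, B, D, E and F are bought as arenes; ethers A–B, E–F and D–E are made; ring C is created last, between the two halves; one global dealkylation ends the route.
5. Stereochemistry: the target has no stereogenic element. The sp3 centres of the cyclobutenone and of the cascade intermediates are racemic and vanish on aromatisation.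

Key step: step 11

Remark: the target is achiral, so the compound as drawn is the only stereoisomer. The eight purchased building blocks (two phenols, three halobenzaldehydes, trichloroethylene, ethyl bromoacetate, and ethoxyacetylene as its hexane solution) are taken to be catalogue compounds.
Shorthand in names: Ar(AB) = 2,6-dimethoxy-4-(2,4,6-trimethoxyphenoxy)phenyl; Ar(DEF) = 2-[3,5-dimethoxy-4-(3,4,5-trimethoxyphenoxy)phenoxy]-3,4,5-trimethoxyphenyl.

**Route**

Step 1
Reactants: 1 2,4,6-trimethoxyphenol; 2 4-fluoro-2,6-dimethoxybenzaldehyde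
Product: 3 AB aldehyde [2,6-dimethoxy-4-(2,4,6-trimethoxyphenoxy)benzaldehyde]
Conditions: Cs2CO3, DMSO, 120 °C, Ar
Reagents that add atoms: none
Why: Nucleophilic aromatic substitution should proceed because the fluoride of 2 is para to the formyl group, which stabilises the Meisenheimer adduct, and the hindered but electron-rich phenoxide of 1 is a competent nucleophile in a hot dipolar aprotic solvent.

Step 2
Reactants: 3 AB aldehyde
Product: 5 AB phenol [2,6-dimethoxy-4-(2,4,6-trimethoxyphenoxy)phenol], via aryl formate 4 (not isolated)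
Conditions: mCPBA (1.1 equiv), NaHCO3, CH2Cl2, 0 °C → rt; Na2S2O3 wash; then K2CO3 (cat.), MeOH, rt
Reagents that add atoms: mCPBA (3-chloroperoxybenzoic acid), OOC(=O)c1cccc(Cl)c1
Why: In this Baeyer–Villiger (Dakin-type) oxidation the aryl group, made electron-rich by two ortho methoxy groups and a para aryloxy group, should migrate in preference to hydrogen, and the phenol is released by methanolysis only after the peracid has been destroyed.

Step 3
Reactants: 5 AB phenol; 6 trichloroethylene
Product: 8 AB dichlorovinyl ether [2-[(E)-1,2-dichloroethenyloxy]-1,3-dimethoxy-5-(2,4,6-trimethoxyphenoxy)benzene], via dichloroacetylene 7 (not isolated)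
Conditions: K2CO3, DMF, 70 °C, Ar
Reagents that add atoms: none
Why: Base eliminates HCl from trichloroethylene and the phenoxide adds anti across the dichloroacetylene formed, which is the established route from phenols to (E)-1,2-dichlorovinyl ethers.

Step 4
Reactants: 8 AB dichlorovinyl ether
Product: 11 AB ethynyl ether [2-(ethynyloxy)-1,3-dimethoxy-5-(2,4,6-trimethoxyphenoxy)benzene], via chloroalkynyl ether 9 (not isolated), via lithium acetylide 10 (not isolated)
Conditions: n-BuLi (2.2 equiv), Et2O, −78 → −40 °C; MeOH, −78 °C; kept as a cold toluene solution and used at once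
Reagents that add atoms: none
Why: In this ynol ether synthesis from a dichlorovinyl ether, vinylic deprotonation and loss of LiCl give 9, chlorine–lithium exchange gives 10, and protonation at low temperature gives the terminal alkyne before the ring positions between two oxygens can be lithiated.

Step 5
Reactants: 12 3,4,5-trimethoxyphenol; 13 4-bromo-3,5-dimethoxybenzaldehyde
Product: 14 EF aldehyde [3,5-dimethoxy-4-(3,4,5-trimethoxyphenoxy)benzaldehyde]
Conditions: CuI (10 mol%), picolinic acid (20 mol%), K3PO4, DMSO, 90 °C, Ar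
Reagents that add atoms: none
Why: This Ullmann diaryl ether coupling uses ligand conditions suited to hindered partners; the para formyl group activates the C–Br bond flanked by two methoxy groups, and phenol 12 is unhindered and electron-rich.

Step 6
Reactants: 14 EF aldehyde
Product: 16 EF phenol [3,5-dimethoxy-4-(3,4,5-trimethoxyphenoxy)phenol], via aryl formate 15 (not isolated)
Conditions: mCPBA (1.1 equiv), NaHCO3, CH2Cl2, 0 °C → rt; Na2S2O3 wash; then K2CO3 (cat.), MeOH, rt
Reagents that add atoms: mCPBA (3-chloroperoxybenzoic acid), OOC(=O)c1cccc(Cl)c1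
Why: Baeyer–Villiger oxidation of a 3,4,5-trioxygenated benzaldehyde gives the aryl formate by aryl migration, as in the conversion of 3,4,5-trimethoxybenzaldehyde into its phenol, and methanolysis frees the phenol.

Step 7
Reactants: 16 EF phenol; 17 2-bromo-3,4,5-trimethoxybenzaldehyde
Product: 18 DEF aldehyde [2-[3,5-dimethoxy-4-(3,4,5-trimethoxyphenoxy)phenoxy]-3,4,5-trimethoxybenzaldehyde]
Conditions: CuI (10 mol%), picolinic acid (20 mol%), K3PO4, DMSO, 100 °C, Ar
Reagents that add atoms: none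
Why: Ullmann coupling at a bromide ortho to a carbonyl group is the classical way to ortho-aryloxy-3,4,5-trimethoxybenzoyl ethers, and the phenol of 16 is unhindered.

Step 8
Reactants: 18 DEF aldehyde
Product: 20 DEF phenol [2-[3,5-dimethoxy-4-(3,4,5-trimethoxyphenoxy)phenoxy]-3,4,5-trimethoxyphenol], via aryl formate 19 (not isolated)
Conditions: mCPBA (1.1 equiv), NaHCO3, CH2Cl2, 0 °C → rt; Na2S2O3 wash; then K2CO3 (cat.), MeOH, rt
Reagents that add atoms: mCPBA (3-chloroperoxybenzoic acid), OOC(=O)c1cccc(Cl)c1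
Why: The migrating ring carries an ortho aryloxy and a para methoxy group, so Baeyer–Villiger oxidation should give the formate cleanly, and methanolysis gives the phenol that will become the ring C–ring D ether oxygen.

Step 9
Reactants: 20 DEF phenol; 21 ethyl bromoacetate
Product: 23 DEF aryloxyacetic acid [2-(Ar(DEF)oxy)acetic acid], via ethyl ester 22 (not isolated)
Conditions: K2CO3, DMF, rt; then LiOH, THF–H2O, rt; 1 M HCl work-up
Reagents that add atoms: lithium hydroxide (aqueous), [Li+].[OH-]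
Why: Williamson O-alkylation of the phenoxide with an α-halo ester and saponification in the same flask are routine, and methyl and diaryl ethers are inert to both.

Step 10
Reactants: 23 DEF aryloxyacetic acid; 24 ethoxyacetylene
Product: 27 DEF cyclobutenone [rac-4-(Ar(DEF)oxy)-3-ethoxycyclobut-2-en-1-one], via acid chloride 25 (not isolated), via aryloxyketene 26 (not isolated)
Conditions: 1-chloro-N,N,2-trimethylpropenylamine, CH2Cl2, 0 °C → rt; then 24 (3 equiv), Et3N (slow addition), 0 °C → rt; Et3N-deactivated silica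
Reagents that add atoms: none
Why: The acid chloride is made under neutral conditions so the electron-rich rings are not acylated, triethylamine then generates aryloxyketene 26, and its thermal [2+2] cycloaddition with ethoxyacetylene (ketene carbonyl carbon to the alkyne terminus) is the standard route to 4-substituted 3-ethoxycyclobutenones.

Step 11
Reactants: 11 AB ethynyl ether; 27 DEF cyclobutenone
Product: 32 ring C phenol [5-(Ar(AB)oxy)-2-(Ar(DEF)oxy)-3-ethoxyphenol], via vinylketene 28 (not isolated), via vinylcyclobutenone 29 (not isolated), via dienylketene 30 (not isolated), via cyclohexadienone 31 (not isolated)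
Conditions: toluene (0.2 M), 80 → 110 °C, sealed tube, Ar; then K2CO3, MeOH, rt
Reagents that add atoms: none
Why: Heating should open 27 by four-electron electrocyclic cleavage of its C1–C4 bond, the C4 aryloxy donor turning outward and lowering the barrier as in other 4-oxygenated cyclobutenones, to give vinylketene 28, whose ketene C=C adds the electron-rich alkyne of 11 in a [2+2] cycloaddition to give 29, which opens again to dienylketene 30. Ring C then closes by thermal disrotatory six-electron electrocyclisation of 30, joining the ketene carbon to the aryloxy-bearing terminus, and enolisation of cyclohexadienone 31 gives the phenol. The closest known reaction is the Danheiser benzannulation of cyclobutenones with alkynyl ethers, here with an aryl group on the ynol oxygen. No stereocentre is created, since the sp3 centres of 27, 29 and 31 are erased on aromatisation. The one selectivity needed is bonding of the alkyne terminus to the ketene carbonyl carbon; the oxygen-polarised triple bond of 11, whose unsubstituted carbon is the nucleophilic one, secures it and places the ring B oxygen meta to the new hydroxyl and para to the ring D oxygen. The aryl group on oxygen has no β-hydrogen, so 11 cannot fragment by retro-ene loss of an alkene, and any product acylated by 28 is returned to 32 by the carbonate–methanol work-up.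

Step 12
Reactants: 32 ring C phenol
Product: 33 CNP0175585.0 [5-[2,6-dihydroxy-4-(2,4,6-trihydroxyphenoxy)phenoxy]-2-[2-[3,5-dihydroxy-4-(3,4,5-trihydroxyphenoxy)phenoxy]-3,4,5-trihydroxyphenoxy]benzene-1,3-diol]
Conditions: BBr3 (30 equiv), CH2Cl2, −78 °C → rt, Ar; ice-water quench; Sephadex LH-20 with degassed solvents
Reagents that add atoms: none
Why: Boron tribromide cleaves aryl methyl and ethyl ethers by bromide attack on the O-alkyl carbon of the borate complex, whereas the five diaryl ethers offer no sp3 carbon and should survive.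

**Compound list**

1 | 2,4,6-trimethoxyphenol | COc1cc(OC)c(O)c(OC)c1 | starting material
2 | 4-fluoro-2,6-dimethoxybenzaldehyde | COc1cc(F)cc(OC)c1C=O | starting material
3 | AB aldehyde, 2,6-dimethoxy-4-(2,4,6-trimethoxyphenoxy)benzaldehyde | COc1cc(OC)c(Oc2cc(OC)c(C=O)c(OC)c2)c(OC)c1 | intermediate
4 | AB aryl formate, 2,6-dimethoxy-4-(2,4,6-trimethoxyphenoxy)phenyl formate | O=COc1c(OC)cc(Oc2c(OC)cc(OC)cc2OC)cc1OC | intermediate
5 | AB phenol, 2,6-dimethoxy-4-(2,4,6-trimethoxyphenoxy)phenol | Oc1c(OC)cc(Oc2c(OC)cc(OC)cc2OC)cc1OC | intermediate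
6 | trichloroethylene | ClC=C(Cl)Cl | starting material
7 | dichloroacetylene | ClC#CCl | intermediate
8 | AB dichlorovinyl ether, 2-[(E)-1,2-dichloroethenyloxy]-1,3-dimethoxy-5-(2,4,6-trimethoxyphenoxy)benzene | Cl/C=C(/Cl)Oc1c(OC)cc(Oc2c(OC)cc(OC)cc2OC)cc1OC | intermediate
9 | AB chloroalkynyl ether, 2-(chloroethynyloxy)-1,3-dimethoxy-5-(2,4,6-trimethoxyphenoxy)benzene | ClC#COc1c(OC)cc(Oc2c(OC)cc(OC)cc2OC)cc1OC | intermediate
10 | lithium acetylide, lithium 2-(Ar(AB)oxy)ethynide | [Li]C#COc1c(OC)cc(Oc2c(OC)cc(OC)cc2OC)cc1OC | intermediate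
11 | AB ethynyl ether, 2-(ethynyloxy)-1,3-dimethoxy-5-(2,4,6-trimethoxyphenoxy)benzene | C#COc1c(OC)cc(Oc2c(OC)cc(OC)cc2OC)cc1OC | intermediate
12 | 3,4,5-trimethoxyphenol | COc1cc(O)cc(OC)c1OC | starting material
13 | 4-bromo-3,5-dimethoxybenzaldehyde | COc1cc(C=O)cc(OC)c1Br | starting material
14 | EF aldehyde, 3,5-dimethoxy-4-(3,4,5-trimethoxyphenoxy)benzaldehyde | COc1cc(C=O)cc(OC)c1Oc1cc(OC)c(OC)c(OC)c1 | intermediate
15 | EF aryl formate, 3,5-dimethoxy-4-(3,4,5-trimethoxyphenoxy)phenyl formate | O=COc1cc(OC)c(Oc2cc(OC)c(OC)c(OC)c2)c(OC)c1 | intermediate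
16 | EF phenol, 3,5-dimethoxy-4-(3,4,5-trimethoxyphenoxy)phenol | Oc1cc(OC)c(Oc2cc(OC)c(OC)c(OC)c2)c(OC)c1 | intermediate
17 | 2-bromo-3,4,5-trimethoxybenzaldehyde | COc1cc(C=O)c(Br)c(OC)c1OC | starting material
18 | DEF aldehyde, 2-[3,5-dimethoxy-4-(3,4,5-trimethoxyphenoxy)phenoxy]-3,4,5-trimethoxybenzaldehyde | COc1cc(C=O)c(Oc2cc(OC)c(Oc3cc(OC)c(OC)c(OC)c3)c(OC)c2)c(OC)c1OC | intermediate
19 | DEF aryl formate, Ar(DEF) formate | O=COc1cc(OC)c(OC)c(OC)c1Oc1cc(OC)c(Oc2cc(OC)c(OC)c(OC)c2)c(OC)c1 | intermediate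
20 | DEF phenol, 2-[3,5-dimethoxy-4-(3,4,5-trimethoxyphenoxy)phenoxy]-3,4,5-trimethoxyphenol | Oc1cc(OC)c(OC)c(OC)c1Oc1cc(OC)c(Oc2cc(OC)c(OC)c(OC)c2)c(OC)c1 | intermediate
21 | ethyl bromoacetate | CCOC(=O)CBr | starting material
22 | ethyl 2-(Ar(DEF)oxy)acetate | CCOC(=O)COc1cc(OC)c(OC)c(OC)c1Oc1cc(OC)c(Oc2cc(OC)c(OC)c(OC)c2)c(OC)c1 | intermediate
23 | 2-(Ar(DEF)oxy)acetic acid | OC(=O)COc1cc(OC)c(OC)c(OC)c1Oc1cc(OC)c(Oc2cc(OC)c(OC)c(OC)c2)c(OC)c1 | intermediate
24 | ethoxyacetylene | CCOC#C | starting material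
25 | 2-(Ar(DEF)oxy)acetyl chloride | ClC(=O)COc1cc(OC)c(OC)c(OC)c1Oc1cc(OC)c(Oc2cc(OC)c(OC)c(OC)c2)c(OC)c1 | intermediate
26 | aryloxyketene, 2-(Ar(DEF)oxy)ethenone | O=C=COc1cc(OC)c(OC)c(OC)c1Oc1cc(OC)c(Oc2cc(OC)c(OC)c(OC)c2)c(OC)c1 | intermediate
27 | DEF cyclobutenone, rac-4-(Ar(DEF)oxy)-3-ethoxycyclobut-2-en-1-one | CCOC1=CC(=O)C1Oc1cc(OC)c(OC)c(OC)c1Oc1cc(OC)c(Oc2cc(OC)c(OC)c(OC)c2)c(OC)c1 | intermediate
28 | vinylketene, (3Z)-4-(Ar(DEF)oxy)-3-ethoxybuta-1,3-dien-1-one | O=C=C/C(OCC)=C/Oc1cc(OC)c(OC)c(OC)c1Oc1cc(OC)c(Oc2cc(OC)c(OC)c(OC)c2)c(OC)c1 | intermediate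
29 | vinylcyclobutenone, rac-3-(Ar(AB)oxy)-4-[(Z)-2-(Ar(DEF)oxy)-1-ethoxyethenyl]cyclobut-2-en-1-one | O=C1C=C(Oc2c(OC)cc(Oc3c(OC)cc(OC)cc3OC)cc2OC)C1/C(OCC)=C/Oc1cc(OC)c(OC)c(OC)c1Oc1cc(OC)c(Oc2cc(OC)c(OC)c(OC)c2)c(OC)c1 | intermediate
30 | dienylketene, (3E,5Z)-3-(Ar(AB)oxy)-6-(Ar(DEF)oxy)-5-ethoxyhexa-1,3,5-trien-1-one | O=C=C/C(Oc1c(OC)cc(Oc2c(OC)cc(OC)cc2OC)cc1OC)=C\C(OCC)=C\Oc1cc(OC)c(OC)c(OC)c1Oc1cc(OC)c(Oc2cc(OC)c(OC)c(OC)c2)c(OC)c1 | intermediate
31 | cyclohexadienone, rac-3-(Ar(AB)oxy)-6-(Ar(DEF)oxy)-5-ethoxycyclohexa-2,4-dien-1-one | O=C1C=C(Oc2c(OC)cc(Oc3c(OC)cc(OC)cc3OC)cc2OC)C=C(OCC)C1Oc1cc(OC)c(OC)c(OC)c1Oc1cc(OC)c(Oc2cc(OC)c(OC)c(OC)c2)c(OC)c1 | intermediate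
32 | ring C phenol, 5-(Ar(AB)oxy)-2-(Ar(DEF)oxy)-3-ethoxyphenol | COc1cc(OC)c(Oc2cc(OC)c(Oc3cc(OCC)c(Oc4cc(OC)c(OC)c(OC)c4Oc4cc(OC)c(Oc5cc(OC)c(OC)c(OC)c5)c(OC)c4)c(O)c3)c(OC)c2)c(OC)c1 | intermediate
33 | CNP0175585.0, 5-[2,6-dihydroxy-4-(2,4,6-trihydroxyphenoxy)phenoxy]-2-[2-[3,5-dihydroxy-4-(3,4,5-trihydroxyphenoxy)phenoxy]-3,4,5-trihydroxyphenoxy]benzene-1,3-diol | Oc1cc(O)c(Oc2cc(O)c(Oc3cc(O)c(Oc4cc(O)c(O)c(O)c4Oc4cc(O)c(Oc5cc(O)c(O)c(O)c5)c(O)c4)c(O)c3)c(O)c2)c(O)c1 | target

**Step count and risks**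

Total step count: 12. Longest linear sequence: 8 steps (steps 5–12, from 12 and 13).

The three steps most likely to fail:

Step 11. Opening of the vinylogous-ester cyclobutenone may be slower than oligomerisation of the terminal ynol ether, or the vinylketene may dimerise, so that the cascade stalls before ring closure. The fallback sets out from DEF phenol 20, gives up the benzannulation, and adds rings C, B and A one at a time with the two reaction types of steps 5 and 6. Copper-catalysed coupling of 20 with bromoaldehyde 13 would give the CDEF aldehyde F1, Baeyer–Villiger oxidation its aryl formate F2, and methanolysis the CDEF phenol F3. A second round with 13 would give the BCDEF aldehyde F4, its aryl formate F5 and the BCDEF phenol F6. Coupling of F6 with 2-iodo-1,3,5-trimethoxybenzene under the same copper conditions would add ring A and give the per-O-methyl hexamer F7. Boron tribromide as in step 12 would then cleave its fifteen methyl ethers and bring the route back at 33.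

Step 4. The terminal aryloxyacetylene may oligomerise or add water during quench and concentration, so that little intact alkyne reaches the key step. The fallback sets out from 8: acetylide 10 is generated as before but quenched with chlorotrimethylsilane, giving the C-silyl ynol ether F8, which should tolerate chromatography and storage. Tetrabutylammonium fluoride in wet THF at −20 °C, immediately before step 11, would release the alkyne and return to the route at 11 as a cold solution.

Step 12. Cleavage of fourteen ethers may stop short at several sites, and the pyrogallol-type rings D and F may oxidise in air during isolation of the free polyphenol. The fallback sets out from 32: after the boron tribromide treatment the crude material is acetylated directly (Ac2O, pyridine) to the pentadecaacetate F9, which can be purified on silica and separated from partly alkylated material. Acid-catalysed methanolysis (HCl in MeOH, rt, Ar) would then remove the acetates without forming oxidisable phenolates and return to the route at 33.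

**Further compounds**

F1 | step 11 | CDEF aldehyde, 4-(Ar(DEF)oxy)-3,5-dimethoxybenzaldehyde | COc1cc(C=O)cc(OC)c1Oc1cc(OC)c(OC)c(OC)c1Oc1cc(OC)c(Oc2cc(OC)c(OC)c(OC)c2)c(OC)c1
F2 | step 11 | CDEF aryl formate, 4-(Ar(DEF)oxy)-3,5-dimethoxyphenyl formate | O=COc1cc(OC)c(Oc2cc(OC)c(OC)c(OC)c2Oc2cc(OC)c(Oc3cc(OC)c(OC)c(OC)c3)c(OC)c2)c(OC)c1
F3 | step 11 | CDEF phenol, 4-(Ar(DEF)oxy)-3,5-dimethoxyphenol | Oc1cc(OC)c(Oc2cc(OC)c(OC)c(OC)c2Oc2cc(OC)c(Oc3cc(OC)c(OC)c(OC)c3)c(OC)c2)c(OC)c1
F4 | step 11 | BCDEF aldehyde, 4-[4-(Ar(DEF)oxy)-3,5-dimethoxyphenoxy]-3,5-dimethoxybenzaldehyde | COc1cc(C=O)cc(OC)c1Oc1cc(OC)c(Oc2cc(OC)c(OC)c(OC)c2Oc2cc(OC)c(Oc3cc(OC)c(OC)c(OC)c3)c(OC)c2)c(OC)c1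
F5 | step 11 | BCDEF aryl formate, 4-[4-(Ar(DEF)oxy)-3,5-dimethoxyphenoxy]-3,5-dimethoxyphenyl formate | O=COc1cc(OC)c(Oc2cc(OC)c(Oc3cc(OC)c(OC)c(OC)c3Oc3cc(OC)c(Oc4cc(OC)c(OC)c(OC)c4)c(OC)c3)c(OC)c2)c(OC)c1
F6 | step 11 | BCDEF phenol, 4-[4-(Ar(DEF)oxy)-3,5-dimethoxyphenoxy]-3,5-dimethoxyphenol | Oc1cc(OC)c(Oc2cc(OC)c(Oc3cc(OC)c(OC)c(OC)c3Oc3cc(OC)c(Oc4cc(OC)c(OC)c(OC)c4)c(OC)c3)c(OC)c2)c(OC)c1
F7 | step 11 | per-O-methyl hexamer (pentadecamethyl ether of the target) | COc1cc(OC)c(Oc2cc(OC)c(Oc3cc(OC)c(Oc4cc(OC)c(OC)c(OC)c4Oc4cc(OC)c(Oc5cc(OC)c(OC)c(OC)c5)c(OC)c4)c(OC)c3)c(OC)c2)c(OC)c1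
F8 | step 4 | C-silyl ynol ether, [2-(Ar(AB)oxy)ethynyl]trimethylsilane | C[Si](C)(C)C#COc1c(OC)cc(Oc2c(OC)cc(OC)cc2OC)cc1OC
F9 | step 12 | pentadecaacetate of the target | CC(=O)Oc1cc(OC(C)=O)c(Oc2cc(OC(C)=O)c(Oc3cc(OC(C)=O)c(Oc4cc(OC(C)=O)c(OC(C)=O)c(OC(C)=O)c4Oc4cc(OC(C)=O)c(Oc5cc(OC(C)=O)c(OC(C)=O)c(OC(C)=O)c5)c(OC(C)=O)c4)c(OC(C)=O)c3)c(OC(C)=O)c2)c(OC(C)=O)c1
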